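**Assumption:** the Cu/Josiphos conjugate addition of MeMgBr to 3-allylcyclopentenone gives the (R)-quaternary centre in useful ee. I also assume the cis- and trans-fused ketones from the aldol/RCM sequence are separable.

## Retrosynthesis
- Ferutinine comes from jaeschkeanadiol by acylating the secondary 4-OH with 4-acetoxybenzoyl chloride and then removing the acetate. The tertiary alcohol does not acylate.
- The anti-1,3-diol comes from a β-hydroxy ketone by Evans–Saksena reduction. That ketone comes from oxidising the secondary OH of a diol, and the diol from iPr–Ce addition to the cyclopentanone of a 5-7 bicycle.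
- The cycloheptene (ring 2) is formed by RCM of a trans-2-(methallyl-carbinol)-1-allyl-1-methylcyclopentanone.
- That diene comes from a one-pot asymmetric Cu-catalysed conjugate addition of Me to 3-allylcyclopentenone (ring 1, quaternary C). The regiodefined enolate is trapped in situ with 3-methylbut-3-enal.

## Forward synthesis

**Step 1**
Reactants: 1 (3-ethoxycyclopent-2-en-1-one), 2 (allylmagnesium bromide)
Product: 3 (3-allylcyclopent-2-en-1-one)
Conditions: 2, THF, 0 °C; then 1 M HCl, rt
Reagents that add atoms: allylMgBr, C=CC[Mg]Br
Why: 1,2-addition of allyl-Grignard to the vinylogous ester, then acid-mediated loss of EtOH, transposes the carbonyl to the enone (Stork–Danheiser). No stereocentre is formed.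

**Step 2**
Reactants: 4 (3-methylbut-3-en-1-ol)
Product: 5 (3-methylbut-3-enal)
Conditions: Dess–Martin periodinane, NaHCO3, CH2Cl2, 0 °C; used crude and cold
Reagents that add atoms: none
Why: mild oxidation of a primary alcohol to the aldehyde without isomerising the β,γ-alkene into conjugation. This is a side branch that supplies the aldol partner.

**Step 3**
Reactants: 3, 6 (methylmagnesium bromide), 5
Product: 7 ((2S,3R)-3-allyl-2-(1-hydroxy-3-methylbut-3-en-1-yl)-3-methylcyclopentan-1-one; carbinol epimers)
Conditions: 6, CuBr·SMe2 (5 mol%), Josiphos ligand (6 mol%, enantiomer chosen for the (R)-quaternary centre), t-BuOMe, –78 °C; then 5, –78 → –40 °C; NH4Cl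
Reagents that add atoms: MeMgBr, C[Mg]Br
Why: asymmetric Cu-catalysed conjugate addition sets the quaternary methyl stereocentre (R). It generates the Mg enolate specifically at C2, the hindered position that LDA would not deprotonate. A tandem aldol (Zimmerman–Traxler type) with 5 then forms C–C(OH). The C2/carbinol stereocentres form as a diastereomer mixture, with the aldehyde preferring to approach anti to the allyl group. The mixture is carried on and sorted out after Step 4.

**Step 4**
Reactants: 7
Product: 8 (trans-fused 4-hydroxy-6,8a-dimethyl-hexahydroazulen-3-one, 6,7-ene; carbinol epimers)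
Conditions: Grubbs II (5 mol%), CH2Cl2 (2 mM), 40 °C
Reagents that add atoms: none (ethylene is lost)
Why: ring-closing metathesis of the terminal allyl and methallyl alkenes forms the trisubstituted cycloheptene. The ring fusion follows the C2 configuration set in Step 3, so the trans-fused isomer (Me and H-3a anti) is isolated by chromatography. The carbinol epimers are carried together because Step 6 removes that centre.

**Step 5**
Reactants: 8, 9 (isopropylmagnesium chloride)
Product: 10 (diol with C3-OH, C3-iPr, C4-OH)
Conditions: 9 (4 equiv), CeCl3 (4 equiv), THF, –78 → –20 °C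
Reagents that add atoms: iPrMgCl, CC(C)[Mg]Cl
Why: organocerium 1,2-addition avoids enolisation, reduction and retro-aldol of the β-alkoxide. The nucleophile attacks the ketone from the face opposite the adjacent C4 ring bond and the angular Me, which sets the tertiary carbinol with OH cis to C4 and iPr trans.

**Step 6**
Reactants: 10
Product: 11 (β-hydroxy ketone, C4=O, tertiary 3-OH)
Conditions: Dess–Martin periodinane, NaHCO3, CH2Cl2, 0 °C → rt
Reagents that add atoms: none
Why: the secondary alcohol is oxidised selectively over the tertiary alcohol and the alkene. This destroys the unwanted C4 carbinol stereochemistry, so the C4 epimers converge.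

**Step 7**
Reactants: 11
Product: 12 (jaeschkeanadiol)
Conditions: Me4NBH(OAc)3, MeCN/AcOH 1:1, –20 → 0 °C
Reagents that add atoms: none (only hydride is delivered)
Why: Evans–Saksena reduction. Hydride is delivered intramolecularly from the boron bound to the tertiary 3-O, so it arrives on the same face as that oxygen. This gives the anti-1,3-diol with the 4-OH configuration of the target.

**Step 8**
Reactants: 12, 13 (4-acetoxybenzoyl chloride)
Product: 14 (4-acetoxybenzoate of 12)
Conditions: 13 (2 equiv), Et3N, DMAP (0.2 equiv), CH2Cl2, 0 °C → rt
Reagents that add atoms: 4-AcOC6H4COCl, CC(=O)Oc1ccc(cc1)C(=O)Cl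
Why: DMAP-catalysed acylation occurs only at the secondary alcohol and retains its configuration. The tertiary alcohol is too hindered to react.

**Step 9**
Reactants: 14
Product: 15 (ferutinine)
Conditions: K2CO3 (1 equiv), MeOH, 0 °C, 15 min
Reagents that add atoms: none
Why: the aryl acetate is far more labile than the hindered, electron-rich 4-hydroxybenzoate alkyl ester, so methanolysis removes only the phenolic acetyl group.

## Compound list
1 | 3-ethoxycyclopent-2-en-1-one | CCOC1=CC(=O)CC1 | starting material
2 | allylmagnesium bromide | C=CC[Mg]Br | reagent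
3 | 3-allylcyclopent-2-en-1-one | C=CCC1=CC(=O)CC1 | intermediate
4 | 3-methylbut-3-en-1-ol | CC(=C)CCO | starting material
5 | 3-methylbut-3-enal | CC(=C)CC=O | intermediate
6 | methylmagnesium bromide | C[Mg]Br | reagent
7 | (2S,3R)-3-allyl-2-(1-hydroxy-3-methylbut-3-enyl)-3-methylcyclopentanone (carbinol unspecified) | C=CC[C@@]1(C)CCC(=O)[C@@H]1C(O)CC(C)=C | intermediate
8 | trans-fused 4-hydroxy-6,8a-dimethylhexahydroazulen-3-one (C4 unspecified) | O=C1CC[C@]2(C)CC=C(C)CC(O)[C@@H]12 | intermediate
9 | isopropylmagnesium chloride | CC(C)[Mg]Cl | reagent
10 | 3-isopropyl-6,8a-dimethyl-octahydroazulene-3,4-diol (C4 unspecified) | CC(C)[C@]1(O)CC[C@]2(C)CC=C(C)CC(O)[C@@H]12 | intermediate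
11 | 3-hydroxy-3-isopropyl-6,8a-dimethyl-hexahydroazulen-4-one | CC(C)[C@]1(O)CC[C@]2(C)CC=C(C)CC(=O)[C@@H]12 | intermediate
12 | jaeschkeanadiol, (3R,3aS,4S,8aR)-6,8a-dimethyl-3-(propan-2-yl)-1,2,3,3a,4,5,8,8a-octahydroazulene-3,4-diol | CC(C)[C@]1(O)CC[C@]2(C)CC=C(C)C[C@H](O)[C@@H]12 | intermediate
13 | 4-acetoxybenzoyl chloride | CC(=O)Oc1ccc(cc1)C(=O)Cl | reagent
14 | jaeschkeanadiol 4-(4-acetoxybenzoate) | CC(C)[C@]1(O)CC[C@]2(C)CC=C(C)C[C@H](OC(=O)c3ccc(OC(C)=O)cc3)[C@@H]12 | intermediate
15 | ferutinine | CC(C)[C@]1(O)CC[C@]2(C)CC=C(C)C[C@H](OC(=O)c3ccc(O)cc3)[C@@H]12 | target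

Total step count: 9. Longest linear sequence: 8 (Steps 1, 3, 4, 5, 6, 7, 8, 9).

## Three steps most likely to fail
1. **Step 3 (asymmetric conjugate addition/aldol).**
   - Possible problems: ee with a cyclopentenone, γ-deprotonation of the allyl enone by the Grignard, isomerisation or enolisation of the β,γ-unsaturated aldehyde, and a poor ring-fusion dr at C2.
   - Fallback: make the quaternary centre by Johnson–Claisen rearrangement of enantioenriched 3-methylcyclopent-2-en-1-ol (lipase or CBS). Convert the acetate side chain to allyl, trap the enolate as a TMS enol ether, and run a Mukaiyama aldol with 5.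
2. **Step 4 (RCM).**
   - Possible problems: forming a trans-fused trisubstituted cycloheptene next to a free β-hydroxy ketone, and retro-aldol or dehydration.
   - Fallback: change the ring closure to an intramolecular Nozaki–Hiyama–Kishi coupling of a vinyl iodide onto an aldehyde, which forms the C4–OH in the ring-closing step.
3. **Step 5 (iPr–Ce addition face selectivity).**
   - Possible problems: the wrong tertiary carbinol epimer, or competing reduction or retro-aldol.
   - Fallback: convert ketone 8 to the vinyl triflate and couple with iPrMgBr/Fe(acac)3 to give the isopropyl cyclopentene. Then use Mukaiyama hydration (Co(acac)2, PhSiH3, O2) or directed epoxidation/reductive opening, and separate epimers.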